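**Plan**

1. Retrosynthesis cuts, in order: the C3=C4 alkene and the ester C–O of the furanone (acyl-ylide annulation); the bond between furanone C5 and the allylic CH2 of the side chain; the Z-trisubstituted C=C (Z-selective olefination); the CH2–C bond between the two side-chain alkenes (allylic alkylation with a vinyl epoxide); the epoxide back to dihydro-β-ionone.
2. Enabling feature: in the furanone ring, O1, C5, C4 and the exocyclic CH2–O on C4 form a 1,3-dihydroxyacetone unit once C3=C4 is cut. C4 is its ketone carbon and C5 an α-carbon, so C5 can be allylated as an azaenolate.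
3. The precursor for that event is the SAMP hydrazone of 2,2-dimethyl-1,3-dioxan-5-one. Its six-membered acetonide ring and its C=N–N bond are not in the target and are removed after the union.
4. Forward: the chain grows from the cyclohexene end (C15 vinyl epoxide, then C17 phosphonate, then C20 Z-allylic bromide), the C3 ketone unit is joined, and the furanone ring is closed last by O-acylation at O1 and intramolecular Wittig closure of C3=C4.
5. Stereochemistry: the tertiary carbinol (S) comes from Sharpless epoxidation with L-(+)-tartrate, its C–O bond being kept in the palladium step; furanone C5 (S) comes from the SAMP auxiliary; the E-alkene from the syn π-allyl complex; the Z-alkene from Still–Gennari olefination.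

Key step: step 14

Remark: the two phosphonates formed in steps 6 and 7 are carried as mixtures of epimers at the phosphorus-bearing carbon (it becomes sp2 in step 8), and the hydrazones are drawn without C=N geometry (either isomer gives the same ketone).

**Route**

Step 1
Reactants: 1 dihydro-β-ionone [4-(2,6,6-trimethylcyclohex-1-en-1-yl)butan-2-one]
Product: 2 ethyl (2E)-3-methyl-5-(2,6,6-trimethylcyclohex-1-en-1-yl)pent-2-enoate
Conditions: (EtO)2P(O)CH2CO2Et, NaH, THF, 0 °C to reflux; minor Z isomer removed by chromatography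
Reagents that add atoms: triethyl phosphonoacetate, CCOC(=O)CP(=O)(OCC)OCC
Why: Horner–Wadsworth–Emmons olefination of a methyl ketone should place the ester anti to the larger chain (E), and the minor Z ester is separable.

Step 2
Reactants: 2 ethyl (2E)-3-methyl-5-(2,6,6-trimethylcyclohex-1-en-1-yl)pent-2-enoate
Product: 3 (2E)-3-methyl-5-(2,6,6-trimethylcyclohex-1-en-1-yl)pent-2-en-1-ol
Conditions: i-Bu2AlH (2.2 equiv), CH2Cl2, −78 to 0 °C; aq. potassium sodium tartrate
Reagents that add atoms: none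
Why: i-Bu2AlH reduction of an enoate is a reliable 1,2-reduction to the allylic alcohol and leaves the alkene geometry untouched.

Step 3
Reactants: 3 (2E)-3-methyl-5-(2,6,6-trimethylcyclohex-1-en-1-yl)pent-2-en-1-ol
Product: 4 {(2S,3S)-3-methyl-3-[2-(2,6,6-trimethylcyclohex-1-en-1-yl)ethyl]oxiran-2-yl}methanol
Conditions: Ti(Oi-Pr)4 (10 mol%), L-(+)-diethyl tartrate (12 mol%), t-BuOOH, 4 Å molecular sieves, CH2Cl2, −20 °C
Reagents that add atoms: tert-butyl hydroperoxide, CC(C)(C)OO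
Why: Sharpless asymmetric epoxidation of an E-3-methyl-2-alken-1-ol with L-(+)-tartrate should give the (2S,3S) epoxide as with geraniol, and the tetrasubstituted ring alkene is not an allylic alcohol and should not react.

Step 4
Reactants: 4 {(2S,3S)-3-methyl-3-[2-(2,6,6-trimethylcyclohex-1-en-1-yl)ethyl]oxiran-2-yl}methanol
Product: 5 (2R,3S)-3-methyl-3-[2-(2,6,6-trimethylcyclohex-1-en-1-yl)ethyl]oxirane-2-carbaldehyde
Conditions: TEMPO (10 mol%), PhI(OAc)2, CH2Cl2, rt
Reagents that add atoms: none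
Why: TEMPO/PhI(OAc)2 oxidation of a primary alcohol stops at the aldehyde under near-neutral conditions that epoxides and alkenes tolerate (the descriptor at C2 changes only through CIP priorities).

Step 5
Reactants: 5 (2R,3S)-3-methyl-3-[2-(2,6,6-trimethylcyclohex-1-en-1-yl)ethyl]oxirane-2-carbaldehyde
Product: 6 (2S,3S)-2-ethenyl-3-methyl-3-[2-(2,6,6-trimethylcyclohex-1-en-1-yl)ethyl]oxirane
Conditions: Ph3PCH3Br, KN(SiMe3)2, THF, 0 °C; then 5, −78 °C to rt
Reagents that add atoms: methyltriphenylphosphonium bromide, C[P+](c1ccccc1)(c1ccccc1)c1ccccc1.[Br-]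
Why: Wittig methylenation of an α,β-epoxy aldehyde is a standard entry to vinyl epoxides and does not touch the epoxide stereocentres.

Step 6
Reactants: 6 (2S,3S)-2-ethenyl-3-methyl-3-[2-(2,6,6-trimethylcyclohex-1-en-1-yl)ethyl]oxirane; 7 methyl 2-[bis(2,2,2-trifluoroethoxy)phosphoryl]acetate
Product: 8 methyl (4E,6S)-2-[bis(2,2,2-trifluoroethoxy)phosphoryl]-6-hydroxy-6-methyl-8-(2,6,6-trimethylcyclohex-1-en-1-yl)oct-4-enoate (both epimers at C2)
Conditions: Pd(PPh3)4 (5 mol%), 7 (2 equiv), THF, 0 °C to rt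
Reagents that add atoms: none
Why: in this Tsuji–Trost alkylation, zerovalent palladium ionises the allylic C–O bond of the vinyl epoxide, the alkoxide deprotonates the phosphonoacetate and the soft carbanion attacks the unsubstituted terminus of the syn π-allyl complex, which should give the E-alkene while the C–O bond at the quaternary carbon, and so the S carbinol, is kept.

Step 7
Reactants: 8 methyl (4E,6S)-2-[bis(2,2,2-trifluoroethoxy)phosphoryl]-6-hydroxy-6-methyl-8-(2,6,6-trimethylcyclohex-1-en-1-yl)oct-4-enoate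
Product: 9 methyl (4E,6S)-2-[bis(2,2,2-trifluoroethoxy)phosphoryl]-6-methyl-6-(triethylsilyloxy)-8-(2,6,6-trimethylcyclohex-1-en-1-yl)oct-4-enoate (both epimers at C2)
Conditions: Et3SiOTf, 2,6-lutidine, CH2Cl2, −78 to 0 °C
Reagents that add atoms: triethylsilyl trifluoromethanesulfonate, CC[Si](CC)(CC)OS(=O)(=O)C(F)(F)F
Why: silyl triflate with 2,6-lutidine is the standard silylation of a hindered tertiary alcohol and masks the hydroxyl for the two carbanion steps that follow.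

Step 8
Reactants: 9 methyl (4E,6S)-2-[bis(2,2,2-trifluoroethoxy)phosphoryl]-6-methyl-6-(triethylsilyloxy)-8-(2,6,6-trimethylcyclohex-1-en-1-yl)oct-4-enoate; 10 2-[(4-methoxybenzyl)oxy]acetaldehyde
Product: 12 methyl (2Z)-4-[(4-methoxybenzyl)oxy]-2-[(2E,4S)-4-methyl-4-(triethylsilyloxy)-6-(2,6,6-trimethylcyclohex-1-en-1-yl)hex-2-en-1-yl]but-2-enoate, via potassium phosphonate carbanion 11 (not isolated)
Conditions: KN(SiMe3)2, 18-crown-6, THF, −78 °C; then 10, −78 °C
Reagents that add atoms: none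
Why: Still–Gennari olefination with an α-substituted bis(trifluoroethyl) phosphonate and an unhindered aldehyde should give the Z enoate (ester cis to the CH2O group) by fast irreversible collapse of the kinetic adduct.

Step 9
Reactants: 12 methyl (2Z)-4-[(4-methoxybenzyl)oxy]-2-[(2E,4S)-4-methyl-4-(triethylsilyloxy)-6-(2,6,6-trimethylcyclohex-1-en-1-yl)hex-2-en-1-yl]but-2-enoate
Product: 13 (2Z)-4-[(4-methoxybenzyl)oxy]-2-[(2E,4S)-4-methyl-4-(triethylsilyloxy)-6-(2,6,6-trimethylcyclohex-1-en-1-yl)hex-2-en-1-yl]but-2-en-1-ol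
Conditions: i-Bu2AlH (2.5 equiv), CH2Cl2, −78 °C; aq. potassium sodium tartrate
Reagents that add atoms: none
Why: i-Bu2AlH 1,2-reduction of the enoate should give the allylic alcohol without affecting the ethers or either alkene.

Step 10
Reactants: 13 (2Z)-4-[(4-methoxybenzyl)oxy]-2-[(2E,4S)-4-methyl-4-(triethylsilyloxy)-6-(2,6,6-trimethylcyclohex-1-en-1-yl)hex-2-en-1-yl]but-2-en-1-ol
Product: 14 (2Z,5E,7S)-3-[(tert-butyldiphenylsilyloxy)methyl]-1-[(4-methoxybenzyl)oxy]-7-methyl-7-(triethylsilyloxy)-9-(2,6,6-trimethylcyclohex-1-en-1-yl)nona-2,5-diene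
Conditions: t-BuPh2SiCl, imidazole, DMF, 0 °C to rt
Reagents that add atoms: tert-butyl(chloro)diphenylsilane, CC(C)(C)[Si](Cl)(c1ccccc1)c1ccccc1
Why: standard silylation of a primary alcohol installs an ether that should survive the oxidative, basic and mildly acidic steps up to the final deprotection.

Step 11
Reactants: 14 (2Z,5E,7S)-3-[(tert-butyldiphenylsilyloxy)methyl]-1-[(4-methoxybenzyl)oxy]-7-methyl-7-(triethylsilyloxy)-9-(2,6,6-trimethylcyclohex-1-en-1-yl)nona-2,5-diene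
Product: 15 (2Z,5E,7S)-3-[(tert-butyldiphenylsilyloxy)methyl]-7-methyl-7-(triethylsilyloxy)-9-(2,6,6-trimethylcyclohex-1-en-1-yl)nona-2,5-dien-1-ol
Conditions: DDQ (1.2 equiv), CH2Cl2–aq. NaH2PO4/Na2HPO4 (pH 7), 0 °C
Reagents that add atoms: none
Why: oxidative cleavage of a 4-methoxybenzyl ether with DDQ is orthogonal to the silyl ethers, and buffering at 0 °C with a small excess should spare the non-conjugated diene.

Step 12
Reactants: 15 (2Z,5E,7S)-3-[(tert-butyldiphenylsilyloxy)methyl]-7-methyl-7-(triethylsilyloxy)-9-(2,6,6-trimethylcyclohex-1-en-1-yl)nona-2,5-dien-1-ol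
Product: 16 (2Z,5E,7S)-1-bromo-3-[(tert-butyldiphenylsilyloxy)methyl]-7-methyl-7-(triethylsilyloxy)-9-(2,6,6-trimethylcyclohex-1-en-1-yl)nona-2,5-diene
Conditions: CBr4, PPh3, CH2Cl2, −20 to 0 °C; used without storage
Reagents that add atoms: carbon tetrabromide, BrC(Br)(Br)Br
Why: the Appel reaction converts a primary allylic alcohol to the bromide by SN2 displacement under neutral conditions, so the Z geometry and the silyl ethers should be retained.

Step 13
Reactants: 17 2,2-dimethyl-1,3-dioxan-5-one; 18 (S)-1-amino-2-(methoxymethyl)pyrrolidine (SAMP)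
Product: 19 (S)-N-(2,2-dimethyl-1,3-dioxan-5-ylidene)-2-(methoxymethyl)pyrrolidin-1-amine
Conditions: benzene, reflux, Dean–Stark trap
Reagents that add atoms: none
Why: condensation of the ketone with the hydrazine under water removal is the standard preparation of this SAMP hydrazone.

Step 14
Reactants: 19 (S)-N-(2,2-dimethyl-1,3-dioxan-5-ylidene)-2-(methoxymethyl)pyrrolidin-1-amine; 16 (2Z,5E,7S)-1-bromo-3-[(tert-butyldiphenylsilyloxy)methyl]-7-methyl-7-(triethylsilyloxy)-9-(2,6,6-trimethylcyclohex-1-en-1-yl)nona-2,5-diene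
Product: 21 (S)-N-{(4S)-4-[(2Z,5E,7S)-3-[(tert-butyldiphenylsilyloxy)methyl]-7-methyl-7-(triethylsilyloxy)-9-(2,6,6-trimethylcyclohex-1-en-1-yl)nona-2,5-dien-1-yl]-2,2-dimethyl-1,3-dioxan-5-ylidene}-2-(methoxymethyl)pyrrolidin-1-amine, via lithium azaenolate 20 (not isolated)
Conditions: 19 (1.3 equiv), t-BuLi (1.3 equiv), THF, −78 °C, 2 h; then 16 (1.0 equiv), THF, −100 °C to rt
Reagents that add atoms: none
Why: t-BuLi removes an α-proton of 19 to give lithium azaenolate 20, in which the dioxane ring fixes the C=C geometry and lithium is held by the azaenolate nitrogen and the methoxymethyl oxygen, and 20 then displaces bromide from the primary allylic carbon of 16 in an SN2 step at −100 °C. The closest known reaction type is the Enders SAMP-hydrazone α-alkylation of 2,2-dimethyl-1,3-dioxan-5-one with alkyl and allylic halides. No ring is closed in this step; the 1,3-dioxane ring and the C=N–N bond are temporary and are cleaved in steps 15 and 16. The new stereocentre (C4 of the dioxane, later C5 of the furanone) is controlled by the (S)-2-(methoxymethyl)pyrrolidine unit, which shields one face of the chelated azaenolate so that the halide enters from the other face and should give the 4S configuration, the same sense of attack as in SAMP alkylations of simple cyclic ketones. The step needs C- over N-alkylation, SN2 over SN2′ attack, monoalkylation and retention of the Z geometry; these are secured by the soft carbon terminus of the azaenolate, the fully substituted γ-carbon of 16, the use of the bromide as limiting reagent with one equivalent of base per hydrazone, and the low temperature, which should exclude ionisation of the allylic bromide.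

Step 15
Reactants: 21 (S)-N-{(4S)-4-[(2Z,5E,7S)-3-[(tert-butyldiphenylsilyloxy)methyl]-7-methyl-7-(triethylsilyloxy)-9-(2,6,6-trimethylcyclohex-1-en-1-yl)nona-2,5-dien-1-yl]-2,2-dimethyl-1,3-dioxan-5-ylidene}-2-(methoxymethyl)pyrrolidin-1-amine
Product: 22 (4S)-4-[(2Z,5E,7S)-3-[(tert-butyldiphenylsilyloxy)methyl]-7-methyl-7-(triethylsilyloxy)-9-(2,6,6-trimethylcyclohex-1-en-1-yl)nona-2,5-dien-1-yl]-2,2-dimethyl-1,3-dioxan-5-one
Conditions: sat. aq. (CO2H)2, Et2O, rt
Reagents that add atoms: water, O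
Why: two-phase oxalic acid hydrolysis is the established non-oxidative cleavage of dioxanone SAMP hydrazones; it should leave the acetonide, the silyl ethers and the alkenes intact and not epimerise the α-centre.

Step 16
Reactants: 22 (4S)-4-[(2Z,5E,7S)-3-[(tert-butyldiphenylsilyloxy)methyl]-7-methyl-7-(triethylsilyloxy)-9-(2,6,6-trimethylcyclohex-1-en-1-yl)nona-2,5-dien-1-yl]-2,2-dimethyl-1,3-dioxan-5-one
Product: 23 (3S,5Z,8E,10S)-6-[(tert-butyldiphenylsilyloxy)methyl]-1,3,10-trihydroxy-10-methyl-12-(2,6,6-trimethylcyclohex-1-en-1-yl)dodeca-5,8-dien-2-one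
Conditions: Dowex 50WX8 (H+ form), MeOH–H2O 9:1, 0 °C to rt
Reagents that add atoms: none
Why: acidic ion-exchange resin is the precedented mild deprotection of dioxanone acetonides to free dihydroxy ketones and should also remove the tertiary triethylsilyl ether while the tert-butyldiphenylsilyl ether stays.

Step 17
Reactants: 23 (3S,5Z,8E,10S)-6-[(tert-butyldiphenylsilyloxy)methyl]-1,3,10-trihydroxy-10-methyl-12-(2,6,6-trimethylcyclohex-1-en-1-yl)dodeca-5,8-dien-2-one
Product: 24 (3S,5Z,8E,10S)-1-(tert-butyldimethylsilyloxy)-6-[(tert-butyldiphenylsilyloxy)methyl]-3,10-dihydroxy-10-methyl-12-(2,6,6-trimethylcyclohex-1-en-1-yl)dodeca-5,8-dien-2-one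
Conditions: t-BuMe2SiCl (1.1 equiv), imidazole, CH2Cl2, −20 to 0 °C
Reagents that add atoms: tert-butyl(chloro)dimethylsilane, CC(C)(C)[Si](C)(C)Cl
Why: silyl chloride/imidazole should react at the primary hydroxyl in preference to the secondary and tertiary ones, leaving the secondary α-hydroxyl as the only acylable position next to the ketone.

Step 18
Reactants: 24 (3S,5Z,8E,10S)-1-(tert-butyldimethylsilyloxy)-6-[(tert-butyldiphenylsilyloxy)methyl]-3,10-dihydroxy-10-methyl-12-(2,6,6-trimethylcyclohex-1-en-1-yl)dodeca-5,8-dien-2-one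
Product: 26 (5S)-4-[(tert-butyldimethylsilyloxy)methyl]-5-[(2Z,5E,7S)-3-[(tert-butyldiphenylsilyloxy)methyl]-7-hydroxy-7-methyl-9-(2,6,6-trimethylcyclohex-1-en-1-yl)nona-2,5-dien-1-yl]furan-2(5H)-one, via phosphoranylidene acetate ester 25 (not isolated)
Conditions: Ph3P=C=C=O (1.5 equiv), toluene, 80 °C
Reagents that add atoms: (triphenylphosphoranylidene)ketene, O=C=C=P(c1ccccc1)(c1ccccc1)c1ccccc1
Why: in the Bestmann butenolide synthesis the α-hydroxyl adds to the ketenylidene phosphorane to give an ester ylide that closes onto the adjacent ketone by intramolecular Wittig reaction (5-membered ring), and the hindered tertiary alcohol should add far more slowly.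

Step 19
Reactants: 26 (5S)-4-[(tert-butyldimethylsilyloxy)methyl]-5-[(2Z,5E,7S)-3-[(tert-butyldiphenylsilyloxy)methyl]-7-hydroxy-7-methyl-9-(2,6,6-trimethylcyclohex-1-en-1-yl)nona-2,5-dien-1-yl]furan-2(5H)-one
Product: 27 (5S)-4-(hydroxymethyl)-5-[(2Z,5E,7S)-7-hydroxy-3-(hydroxymethyl)-7-methyl-9-(2,6,6-trimethylcyclohex-1-en-1-yl)nona-2,5-dien-1-yl]furan-2(5H)-one (target)
Conditions: HF·pyridine, pyridine, THF, 0 °C to rt
Reagents that add atoms: none
Why: buffered HF·pyridine cleaves both primary silyl ethers without the basic conditions that could epimerise the γ-centre of the butenolide or the strong acid that could ionise the tertiary allylic alcohol.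

**Compound list**

1 | dihydro-β-ionone, 4-(2,6,6-trimethylcyclohex-1-en-1-yl)butan-2-one | CC1=C(CCC(C)=O)C(C)(C)CCC1 | starting material
2 | ethyl (2E)-3-methyl-5-(2,6,6-trimethylcyclohex-1-en-1-yl)pent-2-enoate | CC1=C(CC/C(C)=C/C(=O)OCC)C(C)(C)CCC1 | intermediate
3 | (2E)-3-methyl-5-(2,6,6-trimethylcyclohex-1-en-1-yl)pent-2-en-1-ol | CC1=C(CC/C(C)=C/CO)C(C)(C)CCC1 | intermediate
4 | {(2S,3S)-3-methyl-3-[2-(2,6,6-trimethylcyclohex-1-en-1-yl)ethyl]oxiran-2-yl}methanol | CC1=C(CC[C@]2(C)O[C@H]2CO)C(C)(C)CCC1 | intermediate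
5 | (2R,3S)-3-methyl-3-[2-(2,6,6-trimethylcyclohex-1-en-1-yl)ethyl]oxirane-2-carbaldehyde | CC1=C(CC[C@]2(C)O[C@H]2C=O)C(C)(C)CCC1 | intermediate
6 | (2S,3S)-2-ethenyl-3-methyl-3-[2-(2,6,6-trimethylcyclohex-1-en-1-yl)ethyl]oxirane | CC1=C(CC[C@]2(C)O[C@H]2C=C)C(C)(C)CCC1 | intermediate
7 | methyl 2-[bis(2,2,2-trifluoroethoxy)phosphoryl]acetate | COC(=O)CP(=O)(OCC(F)(F)F)OCC(F)(F)F | starting material
8 | methyl (4E,6S)-2-[bis(2,2,2-trifluoroethoxy)phosphoryl]-6-hydroxy-6-methyl-8-(2,6,6-trimethylcyclohex-1-en-1-yl)oct-4-enoate, both epimers at C2 | CC1=C(CC[C@](C)(O)/C=C/CC(C(=O)OC)P(=O)(OCC(F)(F)F)OCC(F)(F)F)C(C)(C)CCC1 | intermediate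
9 | methyl (4E,6S)-2-[bis(2,2,2-trifluoroethoxy)phosphoryl]-6-methyl-6-(triethylsilyloxy)-8-(2,6,6-trimethylcyclohex-1-en-1-yl)oct-4-enoate, both epimers at C2 | CC1=C(CC[C@](C)(O[Si](CC)(CC)CC)/C=C/CC(C(=O)OC)P(=O)(OCC(F)(F)F)OCC(F)(F)F)C(C)(C)CCC1 | intermediate
10 | 2-[(4-methoxybenzyl)oxy]acetaldehyde | COc1ccc(COCC=O)cc1 | starting material
11 | potassium salt of the C2 carbanion of 9 | CC1=C(CC[C@](C)(O[Si](CC)(CC)CC)/C=C/C[C-](C(=O)OC)P(=O)(OCC(F)(F)F)OCC(F)(F)F)C(C)(C)CCC1.[K+] | intermediate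
12 | methyl (2Z)-4-[(4-methoxybenzyl)oxy]-2-[(2E,4S)-4-methyl-4-(triethylsilyloxy)-6-(2,6,6-trimethylcyclohex-1-en-1-yl)hex-2-en-1-yl]but-2-enoate | CC1=C(CC[C@](C)(O[Si](CC)(CC)CC)/C=C/C/C(=C/COCc2ccc(OC)cc2)C(=O)OC)C(C)(C)CCC1 | intermediate
13 | (2Z)-4-[(4-methoxybenzyl)oxy]-2-[(2E,4S)-4-methyl-4-(triethylsilyloxy)-6-(2,6,6-trimethylcyclohex-1-en-1-yl)hex-2-en-1-yl]but-2-en-1-ol | CC1=C(CC[C@](C)(O[Si](CC)(CC)CC)/C=C/C/C(=C/COCc2ccc(OC)cc2)CO)C(C)(C)CCC1 | intermediate
14 | (2Z,5E,7S)-3-[(tert-butyldiphenylsilyloxy)methyl]-1-[(4-methoxybenzyl)oxy]-7-methyl-7-(triethylsilyloxy)-9-(2,6,6-trimethylcyclohex-1-en-1-yl)nona-2,5-diene | CC1=C(CC[C@](C)(O[Si](CC)(CC)CC)/C=C/C/C(=C/COCc2ccc(OC)cc2)CO[Si](c2ccccc2)(c2ccccc2)C(C)(C)C)C(C)(C)CCC1 | intermediate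
15 | (2Z,5E,7S)-3-[(tert-butyldiphenylsilyloxy)methyl]-7-methyl-7-(triethylsilyloxy)-9-(2,6,6-trimethylcyclohex-1-en-1-yl)nona-2,5-dien-1-ol | CC1=C(CC[C@](C)(O[Si](CC)(CC)CC)/C=C/C/C(=C/CO)CO[Si](c2ccccc2)(c2ccccc2)C(C)(C)C)C(C)(C)CCC1 | intermediate
16 | (2Z,5E,7S)-1-bromo-3-[(tert-butyldiphenylsilyloxy)methyl]-7-methyl-7-(triethylsilyloxy)-9-(2,6,6-trimethylcyclohex-1-en-1-yl)nona-2,5-diene | CC1=C(CC[C@](C)(O[Si](CC)(CC)CC)/C=C/C/C(=C/CBr)CO[Si](c2ccccc2)(c2ccccc2)C(C)(C)C)C(C)(C)CCC1 | intermediate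
17 | 2,2-dimethyl-1,3-dioxan-5-one | CC1(C)OCC(=O)CO1 | starting material
18 | (S)-1-amino-2-(methoxymethyl)pyrrolidine (SAMP) | COC[C@@H]1CCCN1N | starting material
19 | (S)-N-(2,2-dimethyl-1,3-dioxan-5-ylidene)-2-(methoxymethyl)pyrrolidin-1-amine | COC[C@@H]1CCCN1N=C1COC(C)(C)OC1 | intermediate
20 | lithium azaenolate of 19 | COC[C@@H]1CCCN1[N-]C1=COC(C)(C)OC1.[Li+] | intermediate
21 | (S)-N-{(4S)-4-[(2Z,5E,7S)-3-[(tert-butyldiphenylsilyloxy)methyl]-7-methyl-7-(triethylsilyloxy)-9-(2,6,6-trimethylcyclohex-1-en-1-yl)nona-2,5-dien-1-yl]-2,2-dimethyl-1,3-dioxan-5-ylidene}-2-(methoxymethyl)pyrrolidin-1-amine (C=N geometry not specified) | CC1=C(CC[C@](C)(O[Si](CC)(CC)CC)/C=C/C/C(=C/C[C@@H]2OC(C)(C)OCC2=NN2CCC[C@H]2COC)CO[Si](c2ccccc2)(c2ccccc2)C(C)(C)C)C(C)(C)CCC1 | intermediate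
22 | (4S)-4-[(2Z,5E,7S)-3-[(tert-butyldiphenylsilyloxy)methyl]-7-methyl-7-(triethylsilyloxy)-9-(2,6,6-trimethylcyclohex-1-en-1-yl)nona-2,5-dien-1-yl]-2,2-dimethyl-1,3-dioxan-5-one | CC1=C(CC[C@](C)(O[Si](CC)(CC)CC)/C=C/C/C(=C/C[C@@H]2OC(C)(C)OCC2=O)CO[Si](c2ccccc2)(c2ccccc2)C(C)(C)C)C(C)(C)CCC1 | intermediate
23 | (3S,5Z,8E,10S)-6-[(tert-butyldiphenylsilyloxy)methyl]-1,3,10-trihydroxy-10-methyl-12-(2,6,6-trimethylcyclohex-1-en-1-yl)dodeca-5,8-dien-2-one | CC1=C(CC[C@](C)(O)/C=C/C/C(=C/C[C@H](O)C(=O)CO)CO[Si](c2ccccc2)(c2ccccc2)C(C)(C)C)C(C)(C)CCC1 | intermediate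
24 | (3S,5Z,8E,10S)-1-(tert-butyldimethylsilyloxy)-6-[(tert-butyldiphenylsilyloxy)methyl]-3,10-dihydroxy-10-methyl-12-(2,6,6-trimethylcyclohex-1-en-1-yl)dodeca-5,8-dien-2-one | CC1=C(CC[C@](C)(O)/C=C/C/C(=C/C[C@H](O)C(=O)CO[Si](C)(C)C(C)(C)C)CO[Si](c2ccccc2)(c2ccccc2)C(C)(C)C)C(C)(C)CCC1 | intermediate
25 | (triphenylphosphoranylidene)acetate ester of the C3 hydroxyl of 24 | CC1=C(CC[C@](C)(O)/C=C/C/C(=C/C[C@H](OC(=O)C=P(c2ccccc2)(c2ccccc2)c2ccccc2)C(=O)CO[Si](C)(C)C(C)(C)C)CO[Si](c2ccccc2)(c2ccccc2)C(C)(C)C)C(C)(C)CCC1 | intermediate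
26 | (5S)-4-[(tert-butyldimethylsilyloxy)methyl]-5-[(2Z,5E,7S)-3-[(tert-butyldiphenylsilyloxy)methyl]-7-hydroxy-7-methyl-9-(2,6,6-trimethylcyclohex-1-en-1-yl)nona-2,5-dien-1-yl]furan-2(5H)-one | CC1=C(CC[C@](C)(O)/C=C/C/C(=C/C[C@@H]2OC(=O)C=C2CO[Si](C)(C)C(C)(C)C)CO[Si](c2ccccc2)(c2ccccc2)C(C)(C)C)C(C)(C)CCC1 | intermediate
27 | (5S)-4-(hydroxymethyl)-5-[(2Z,5E,7S)-7-hydroxy-3-(hydroxymethyl)-7-methyl-9-(2,6,6-trimethylcyclohex-1-en-1-yl)nona-2,5-dien-1-yl]furan-2(5H)-one | CC1=C(CC[C@](C)(O)/C=C/C/C(=C/C[C@@H]2OC(=O)C=C2CO)CO)C(C)(C)CCC1 | target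

**Step count and risks**

Total step count: 19. Longest linear sequence: 18 steps (steps 1 to 12 and 14 to 19, from dihydro-β-ionone); step 13 is a one-step branch.

Steps most likely to fail:

Step 14. The bulky, functionalised allylic bromide may react too slowly at −100 °C, so that warming erodes the facial selectivity or lets proton transfer and elimination compete. The fallback sets out from 16 and comes back at 23, using a glycolate auxiliary instead of the hydrazone. The sodium enolate (NaN(SiMe3)2, THF, −78 to −45 °C) of the known imide (R)-4-benzyl-3-{[(4-methoxybenzyl)oxy]acetyl}oxazolidin-2-one is alkylated with 16 (Evans–Crimmins glycolate alkylation, benzyl group shielding one enolate face) to give the N-acyl oxazolidinone F1. Transamidation with MeNH(OMe)·HCl/AlMe3 gives the Weinreb amide F2. Addition of (4-methoxybenzyloxy)methyllithium (from Bu3SnCH2OCH2C6H4OMe and n-BuLi, THF, −78 °C) gives the bis(4-methoxybenzyl) ketone F3. Buffered DDQ removes both benzyl ethers to give the dihydroxy ketone F4. PPTS in MeOH then removes the tertiary triethylsilyl ether and delivers 23.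

Step 16. While the deactivated α-keto acetonide is hydrolysed, the α-hydroxy ketone may enolise (epimerisation at the carbinol carbon or ketol shift) and the tertiary allylic alcohol may ionise. The fallback sets out from 22 and comes back at 26, and never frees the hydroxy ketone. Wittig methylenation of 22 (Ph3P=CH2, THF, −78 to 0 °C) gives the methylidene dioxane F5. Its now allylic acetonide and the triethylsilyl ether should fall to catalytic camphorsulfonic acid in MeOH at 0 °C to give the triol F6. Silylation of the primary hydroxyl (t-BuMe2SiCl, imidazole) gives the diol F7. Acryloyl chloride and Et3N (CH2Cl2, −78 °C) acylate the secondary hydroxyl to give the acrylate F8. Ring-closing metathesis with the second-generation Grubbs catalyst (CH2Cl2, 40 °C) closes the five-membered lactone between the acrylate and the 1,1-disubstituted alkene to give 26.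

Step 18. The basic ylide may epimerise the α-hydroxy ketone before ring closure, or add slowly to the tertiary alcohol as well. The fallback sets out from 24 and comes back at 26, separating acylation from ring closure. The secondary hydroxyl is esterified with (diethoxyphosphoryl)acetic acid (DCC, cat. DMAP, CH2Cl2, 0 °C) to give the phosphonoacetate F9. The intramolecular Horner–Wadsworth–Emmons reaction under Masamune–Roush conditions (LiCl, i-Pr2NEt, MeCN, rt) then gives 26.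

Further compounds
F1 | step 14 | (4R)-4-benzyl-3-{(2S,4Z,7E,9S)-5-[(tert-butyldiphenylsilyloxy)methyl]-2-[(4-methoxybenzyl)oxy]-9-methyl-9-(triethylsilyloxy)-11-(2,6,6-trimethylcyclohex-1-en-1-yl)undeca-4,7-dienoyl}oxazolidin-2-one | CC1=C(CC[C@](C)(O[Si](CC)(CC)CC)/C=C/C/C(=C/C[C@H](OCc2ccc(OC)cc2)C(=O)N2C(=O)OC[C@H]2Cc2ccccc2)CO[Si](c2ccccc2)(c2ccccc2)C(C)(C)C)C(C)(C)CCC1
F2 | step 14 | (2S,4Z,7E,9S)-5-[(tert-butyldiphenylsilyloxy)methyl]-N-methoxy-2-[(4-methoxybenzyl)oxy]-N,9-dimethyl-9-(triethylsilyloxy)-11-(2,6,6-trimethylcyclohex-1-en-1-yl)undeca-4,7-dienamide | CC1=C(CC[C@](C)(O[Si](CC)(CC)CC)/C=C/C/C(=C/C[C@H](OCc2ccc(OC)cc2)C(=O)N(C)OC)CO[Si](c2ccccc2)(c2ccccc2)C(C)(C)C)C(C)(C)CCC1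
F3 | step 14 | (3S,5Z,8E,10S)-6-[(tert-butyldiphenylsilyloxy)methyl]-1,3-bis[(4-methoxybenzyl)oxy]-10-methyl-10-(triethylsilyloxy)-12-(2,6,6-trimethylcyclohex-1-en-1-yl)dodeca-5,8-dien-2-one | CC1=C(CC[C@](C)(O[Si](CC)(CC)CC)/C=C/C/C(=C/C[C@H](OCc2ccc(OC)cc2)C(=O)COCc2ccc(OC)cc2)CO[Si](c2ccccc2)(c2ccccc2)C(C)(C)C)C(C)(C)CCC1
F4 | step 14 | (3S,5Z,8E,10S)-6-[(tert-butyldiphenylsilyloxy)methyl]-1,3-dihydroxy-10-methyl-10-(triethylsilyloxy)-12-(2,6,6-trimethylcyclohex-1-en-1-yl)dodeca-5,8-dien-2-one | CC1=C(CC[C@](C)(O[Si](CC)(CC)CC)/C=C/C/C(=C/C[C@H](O)C(=O)CO)CO[Si](c2ccccc2)(c2ccccc2)C(C)(C)C)C(C)(C)CCC1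
F5 | step 16 | (4S)-4-[(2Z,5E,7S)-3-[(tert-butyldiphenylsilyloxy)methyl]-7-methyl-7-(triethylsilyloxy)-9-(2,6,6-trimethylcyclohex-1-en-1-yl)nona-2,5-dien-1-yl]-2,2-dimethyl-5-methylidene-1,3-dioxane | CC1=C(CC[C@](C)(O[Si](CC)(CC)CC)/C=C/C/C(=C/C[C@@H]2OC(C)(C)OCC2=C)CO[Si](c2ccccc2)(c2ccccc2)C(C)(C)C)C(C)(C)CCC1
F6 | step 16 | (3S,5Z,8E,10S)-6-[(tert-butyldiphenylsilyloxy)methyl]-10-methyl-2-methylidene-12-(2,6,6-trimethylcyclohex-1-en-1-yl)dodeca-5,8-diene-1,3,10-triol | CC1=C(CC[C@](C)(O)/C=C/C/C(=C/C[C@H](O)C(=C)CO)CO[Si](c2ccccc2)(c2ccccc2)C(C)(C)C)C(C)(C)CCC1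
F7 | step 16 | (3S,5Z,8E,10S)-1-(tert-butyldimethylsilyloxy)-6-[(tert-butyldiphenylsilyloxy)methyl]-10-methyl-2-methylidene-12-(2,6,6-trimethylcyclohex-1-en-1-yl)dodeca-5,8-diene-3,10-diol | CC1=C(CC[C@](C)(O)/C=C/C/C(=C/C[C@H](O)C(=C)CO[Si](C)(C)C(C)(C)C)CO[Si](c2ccccc2)(c2ccccc2)C(C)(C)C)C(C)(C)CCC1
F8 | step 16 | (3S,5Z,8E,10S)-1-(tert-butyldimethylsilyloxy)-6-[(tert-butyldiphenylsilyloxy)methyl]-10-hydroxy-10-methyl-2-methylidene-12-(2,6,6-trimethylcyclohex-1-en-1-yl)dodeca-5,8-dien-3-yl prop-2-enoate | CC1=C(CC[C@](C)(O)/C=C/C/C(=C/C[C@H](OC(=O)C=C)C(=C)CO[Si](C)(C)C(C)(C)C)CO[Si](c2ccccc2)(c2ccccc2)C(C)(C)C)C(C)(C)CCC1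
F9 | step 18 | (3S,5Z,8E,10S)-1-(tert-butyldimethylsilyloxy)-6-[(tert-butyldiphenylsilyloxy)methyl]-10-hydroxy-10-methyl-2-oxo-12-(2,6,6-trimethylcyclohex-1-en-1-yl)dodeca-5,8-dien-3-yl 2-(diethoxyphosphoryl)acetate | CC1=C(CC[C@](C)(O)/C=C/C/C(=C/C[C@H](OC(=O)CP(=O)(OCC)OCC)C(=O)CO[Si](C)(C)C(C)(C)C)CO[Si](c2ccccc2)(c2ccccc2)C(C)(C)C)C(C)(C)CCC1
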